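The numbers in the tables were generated by integration with constants of no real substance; noise was put on by code.

The ratio of right-handed to left-handed product is the small thing we reckon here, and the excess asked for is what remains after it. A racemic substrate meets a single-handed coupling partner while a racemization catalyst interconverts the two hands, which makes this a dynamic kinetic resolution.

the same everywhere: left-handed substrate 0.25 M; right-handed substrate 0.25 M

| flask | coupling partner | racemization catalyst | temperature | remark | time |
|---|---|---|---|---|---|
| ochre | 1 M | 13 mM | 94 °C | run made earlier |  |
| violet | 1 M | 30 mM | 102 °C | run made earlier |  |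
| dawn | 1.00 M | 20 mM | 105 °C |  | 3.0 min |
| noon | 1.00 M | 20 mM | 90 °C |  | 3.0 min |

- ochre (time / min: left-handed product / %, right-handed product / %, left-handed substrate / %): 0.417: 21, 0, 32; 1.33: 43, 5, 21; 2.50: 59, 1, 15; 3.00: 66, 0, 12; 5.00: 81, 1, 8
- violet (time / min: left-handed product / %, right-handed product / %, left-handed substrate / %): 0.250: 20, 0, 36; 0.417: 32, 1, 30; 0.833: 45, 0, 21; 1.50: 65, 1, 17; 3.00: 81, 2, 5

(scatter of a reading: 1.5 percentage points)

- coupling partner is single-handed; left-handed substrate and right-handed substrate are mirror images of each other, charged as a racemate, each of them at the stated concentration
- an excess is the difference of the two amounts in percent of their sum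
- an excess is below zero if the other one leads
- the handed part of coupling partner does not stay in what it makes, so the products of the two hands are mirror images too

1. which flask leads in excess of left-handed product over right-handed product ("all alike" within 1.5 percentage points) (dawn / noon / all alike)
2. excess of left-handed product over right-handed product at the end, dawn
3. excess of left-handed product over right-handed product at the end, noon

Two numbers seem not to fit. Left-handed substrate is 50.0% of the charge, yet the ochre run's last reading shows 81% left-handed product. So right-handed substrate must have crossed over through the catalyst before coupling, and what coupled without crossing is small. We call that the leak ℓ, the summed right-handed product over the summed left-handed product 2.14%, with both runs pooled. Taken apart, the runs read: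

ℓ(ochre) = 2.59%

ℓ(violet) = 1.65%

Their gap of 0.94 percentage points is less than the scatter of the ochre ratio alone, 1.2 points, so we use the pooled value for both new flasks:

excess = (1 − ℓ)/(1 + ℓ) = 95.8%

Our reckoning therefore gives dawn and noon one number and calls them alike. The forecast says all alike, with 95% for dawn and 96% for noon: “This is within the tolerance, so the flasks are effectively alike.”

The flasks give 95.2% for dawn and 95.6% for noon, so the verdict is all alike.

    coupling partner + right-handed substrate → right-handed product (k = 2.53 × 10⁻⁴ M⁻¹ s⁻¹, Ea = 82.0 kJ mol⁻¹)
    coupling partner → decomposition product (k = 2.69 × 10⁻⁵ s⁻¹, Ea = 128 kJ mol⁻¹)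
    left-handed substrate + racemization catalyst ⇌ right-handed substrate + racemization catalyst, rate k3*[racemization catalyst]*[left-handed substrate] forward; the back reaction follows from the equilibrium constant (k = 0.830 M⁻¹ s⁻¹, Ea = 67.0 kJ mol⁻¹)
    coupling partner + left-handed substrate → left-handed product (k = 0.0147 M⁻¹ s⁻¹, Ea = 78.0 kJ mol⁻¹)
    (constants at 90 °C)

Noon ends with right-handed over left-handed substrate at 1.36. Noon's neighbour with 0.050 M of racemization catalyst ends with that substrate ratio lower, at 1.13. As an estimate, we let the carried ℓ of 2.14% follow that ratio, which gives 1.78% for the neighbour. The same rule then gives an excess of 96.5%, and that neighbour flask stands at 96.2%.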